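**Plan**
- Retrosynthesis: cut first the sp3–sp2 bond between the two-carbon arm on C1 and the dienyl chain (bicyclic alkyl iodide plus a dienyl iodide from cis-α-irone), then C1–C2 of the 6-oxabicyclo[3.2.1]octane, then the exocyclic C1=C bond and O6–C7 of the remaining oxolane, and last C5–C4 and C5–C8 of the open chain.
- Enabling feature: C1 (quaternary bridgehead) and C2 (methyl carbinol) are neighbouring, fully substituted carbons of the carbocyclic six-membered ring, while C5, O6, C7 and C8 lie in an oxolane. Both congested centres can therefore be made in one event by bonding a methyl-ketone carbon (C2, on the C5 side chain) to an alkylidene carbon (C1) of that preformed oxolane.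
- Forward order: aldol (C5–C8); oxidation and Grignard addition (C5–C4); carbenoid O–H insertion (oxolan-3-one, ring 1); Wittig (C1 enoate); SmI2 cyclisation (cyclohexane, ring 2); Negishi coupling of the side chain; C10 oxidation and desilylation.
- Stereochemistry: C9 from (R)-Roche ester; C8 from an oxazolidinone-controlled aldol; C5 from a 1,3-chelate-controlled Grignard addition; C1 and C2 in the ketyl–enoate cyclisation; the cyclohexene centres from (1R,5S)-cis-α-irone; the trisubstituted E-alkene from syn-carboalumination.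

Key step: step 16

Assumption: (1R,5S)-cis-α-irone is taken as available in enantiopure form (orris-derived or resolved material), so the two cyclohexene stereocentres are bought, not made.

Conventions: C1–C8 (O6) are the atoms of the 6-oxabicyclo[3.2.1]octane of the target, C9 and C10 the α- and carbonyl carbons of its propanal arm; the same labels are used for the acyclic and oxolane precursors. TBS = tert-butyldimethylsilyl, TBDPS = tert-butyldiphenylsilyl, TMS = trimethylsilyl; TBSO, TBDPSO and TMSO are the corresponding silyloxy groups.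

**Step 1**
Reactants: 1 δ-valerolactone (oxan-2-one)
Product: 4 5-(TBDPSO)pentanoic acid, via sodium 5-hydroxypentanoate 2 (not isolated), via bis-silylated silyl ester 3 (not isolated)
Conditions: NaOH (1 equiv), MeOH/H2O, 60 °C, evaporate; TBDPSCl (2.2 equiv), imidazole, DMF, rt; THF/1 M HCl, rt
Reagents that add atoms: sodium hydroxide, [Na+].[OH-]; tert-butyl(chloro)diphenylsilane, CC(C)(C)[Si](Cl)(c1ccccc1)c1ccccc1
Why: Saponification opens the lactone, exhaustive silylation gives silyl ether plus silyl ester, and the labile silyl ester alone is hydrolysed by dilute acid, leaving the primary TBDPS ether.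

**Step 2**
Reactants: 4 5-(TBDPSO)pentanoic acid; 5 (4R)-4-benzyl-1,3-oxazolidin-2-one
Product: 7 (4R)-4-benzyl-3-[5-(TBDPSO)pentanoyl]-1,3-oxazolidin-2-one, via mixed pivalic anhydride 6 (not isolated)
Conditions: PivCl, Et3N, THF, −20 → 0 °C; then 5, LiCl, rt
Reagents that add atoms: none
Why: N-acylation of the oxazolidinone through the mixed pivalic anhydride (LiCl/Et3N activation) is the standard mild entry to Evans imides and touches no stereocentre.

**Step 3**
Reactants: 8 methyl (2R)-3-hydroxy-2-methylpropanoate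
Product: 9 methyl (2R)-2-methyl-3-(TBSO)propanoate
Conditions: TBSCl, imidazole, CH2Cl2, 0 °C → rt
Reagents that add atoms: tert-butyl(chloro)dimethylsilane, CC(C)(C)[Si](C)(C)Cl
Why: Imidazole-promoted silylation of the primary alcohol (silyl ether formation) leaves the α-stereocentre untouched.

**Step 4**
Reactants: 9 methyl (2R)-2-methyl-3-(TBSO)propanoate
Product: 10 (2R)-2-methyl-3-(TBSO)propanal
Conditions: DIBAL-H (1.05 equiv), CH2Cl2, −78 °C; Rochelle salt work-up
Reagents that add atoms: none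
Why: Partial reduction of the ester with one equivalent of DIBAL-H at −78 °C should deliver the aldehyde on work-up; it is used crude and at once because C9 is configurationally labile.

**Step 5**
Reactants: 7 (4R)-4-benzyl-3-[5-(TBDPSO)pentanoyl]-1,3-oxazolidin-2-one; 10 (2R)-2-methyl-3-(TBSO)propanal
Product: 12 (4R)-4-benzyl-3-[(2R,3S,4R)-3-hydroxy-4-methyl-5-(TBSO)-2-[3-(TBDPSO)propyl]pentanoyl]-1,3-oxazolidin-2-one, via dibutylboron enolate 11 (not isolated)
Conditions: Bu2BOTf, i-Pr2NEt, CH2Cl2, −78 → 0 °C; 10, −78 → 0 °C; pH 7 buffer, MeOH, 30% H2O2, 0 °C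
Reagents that add atoms: none
Why: Evans syn-aldol reaction: the (Z)-boron enolate reacts through a Zimmerman–Traxler chair on the face left open by the (R)-benzyl auxiliary, which should fix C8 independently of the aldehyde α-centre C9 (carried in from 10), while the syn carbinol formed at C5 is oxidised in step 8.

**Step 6**
Reactants: 12 the aldol adduct
Product: 13 (2S,3S,4R)-4-methyl-5-(TBSO)-2-[3-(TBDPSO)propyl]pentane-1,3-diol
Conditions: LiBH4, MeOH (1 equiv), THF, 0 °C
Reagents that add atoms: none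
Why: Reductive cleavage of the acyl oxazolidinone with LiBH4 should give the primary alcohol (the future C1) and return the auxiliary without touching C8, C5 or C9.

**Step 7**
Reactants: 13 the 1,3-diol
Product: 15 (2R,3S,4S)-4-[(benzyloxy)methyl]-2-methyl-1-(TBSO)-7-(TBDPSO)heptan-3-ol, via stannylene acetal 14 (not isolated)
Conditions: Bu2SnO, toluene, reflux (Dean–Stark); BnBr, Bu4NI, toluene, 90 °C
Reagents that add atoms: benzyl bromide, BrCc1ccccc1
Why: Stannylene-acetal-mediated regioselective O-alkylation activates the primary oxygen of the 1,3-diol and should give the primary benzyl ether that later serves as the chelating group.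

**Step 8**
Reactants: 15 the secondary alcohol
Product: 16 (2R,4S)-4-[(benzyloxy)methyl]-2-methyl-1-(TBSO)-7-(TBDPSO)heptan-3-one
Conditions: Dess–Martin periodinane, NaHCO3, CH2Cl2, 0 °C → rt
Reagents that add atoms: none
Why: Buffered Dess–Martin oxidation converts the C5 carbinol into the ketone under non-epimerising conditions, leaving the flanking C8 and C9 centres intact.

**Step 9**
Reactants: 16 the ketone; 17 2-(2-bromoethyl)-2-methyl-1,3-dioxolane
Product: 19 (2R,3S,4S)-4-[(benzyloxy)methyl]-2-methyl-3-[2-(2-methyl-1,3-dioxolan-2-yl)ethyl]-1-(TBSO)-7-(TBDPSO)heptan-3-ol, via Grignard reagent 18 (not isolated)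
Conditions: 17, Mg, THF, 25–30 °C; then 16, MgBr2·OEt2, CH2Cl2, −78 °C, add 18, −78 → −40 °C; aqueous work-up
Reagents that add atoms: none
Why: Cram-chelate-controlled Grignard addition: magnesium ties the ketone oxygen to the β-benzyloxy oxygen and the alkyl group should enter anti to the C8 propyl branch, a face that is also anti to the C9 methyl group in the analogous chelate on the other side, so both neighbouring centres direct C5 the same way.

**Step 10**
Reactants: 19 the benzyl ether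
Product: 20 (2R,3S,4S)-4-(hydroxymethyl)-2-methyl-3-[2-(2-methyl-1,3-dioxolan-2-yl)ethyl]-1-(TBSO)-7-(TBDPSO)heptan-3-ol
Conditions: H2 (1 atm), 10% Pd/C, EtOAc, rt
Reagents that add atoms: none
Why: Hydrogenolysis of the benzyl ether over Pd/C in a neutral solvent should leave both silyl ethers and the dioxolane intact.

**Step 11**
Reactants: 20 the primary/tertiary diol
Product: 21 (2R,3S,4R)-3-hydroxy-4-methyl-3-[2-(2-methyl-1,3-dioxolan-2-yl)ethyl]-5-(TBSO)-2-[3-(TBDPSO)propyl]pentanoic acid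
Conditions: TEMPO (cat.), NaClO2, NaOCl (cat.), MeCN/pH 6.7 phosphate buffer, 35 °C
Reagents that add atoms: sodium chlorite, [Na+].[O-]Cl=O
Why: TEMPO-catalysed oxidation with chlorite as terminal oxidant takes the primary alcohol through the aldehyde to the acid at near-neutral pH; the tertiary alcohol cannot be oxidised and the ketal and silyl ethers tolerate the buffer.

**Step 12**
Reactants: 21 the β-hydroxy acid
Product: 23 (3R,4S,5R)-1-diazo-4-hydroxy-5-methyl-4-[2-(2-methyl-1,3-dioxolan-2-yl)ethyl]-6-(TBSO)-3-[3-(TBDPSO)propyl]hexan-2-one, via mixed carbonic anhydride 22 (not isolated)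
Conditions: ClCO2Et, Et3N, THF, −15 °C; CH2N2, Et2O, 0 °C → rt
Reagents that add atoms: diazomethane, C=[N+]=[N-]
Why: Acylation of diazomethane by the mixed carbonic anhydride (the first stage of an Arndt–Eistert sequence) should give the α-diazoketone, the hindered tertiary hydroxyl being too slow to compete for the anhydride at −15 °C.

**Step 13**
Reactants: 23 the diazoketone
Product: 24 (4R,5S)-5-[2-(2-methyl-1,3-dioxolan-2-yl)ethyl]-5-[(2R)-1-(TBSO)propan-2-yl]-4-[3-(TBDPSO)propyl]oxolan-3-one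
Conditions: Rh2(OAc)4 (1 mol %), CH2Cl2, rt, slow addition
Reagents that add atoms: none
Why: Rhodium(II)-carbenoid O–H insertion into the tertiary alcohol closes the five-membered O6–C7 ring under neutral conditions, so the α-centre C8 of the new ketone should not epimerise.

**Step 14**
Reactants: 24 the oxolan-3-one
Product: 25 ethyl (2Z)-2-[(4S,5R)-5-[2-(2-methyl-1,3-dioxolan-2-yl)ethyl]-5-[(2R)-1-(TBSO)propan-2-yl]-4-[3-(TBDPSO)propyl]oxolan-3-ylidene]acetate
Conditions: Ph3P=CHCO2Et, toluene, 80 °C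
Reagents that add atoms: ethyl (triphenylphosphoranylidene)acetate, CCOC(=O)C=P(c1ccccc1)(c1ccccc1)c1ccccc1
Why: Wittig olefination with the stabilised ylide on the inductively activated 3-oxo-oxolane works without added base, which protects the epimerisable C8; the ester should sit cis to the ring CH2 (Z) to avoid the C8 branch, and either geometry serves the next steps.

**Step 15**
Reactants: 25 the ketal enoate
Product: 26 ethyl (2Z)-2-[(4S,5R)-5-(3-oxobutyl)-5-[(2R)-1-(TBSO)propan-2-yl]-4-[3-(TBDPSO)propyl]oxolan-3-ylidene]acetate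
Conditions: PPTS, acetone/H2O (10:1), 45 °C
Reagents that add atoms: water, O
Why: Mild acid-catalysed hydrolysis of the dioxolane frees the methyl ketone, while primary TBS and TBDPS ethers and the enoate should tolerate PPTS in wet acetone.

**Step 16**
Reactants: 26 the keto enoate
Product: 27 ethyl 2-[(1S,2S,5R,8S)-2-hydroxy-2-methyl-5-[(2R)-1-(TBSO)propan-2-yl]-8-[3-(TBDPSO)propyl]-6-oxabicyclo[3.2.1]octan-1-yl]acetate
Conditions: SmI2 (3 equiv), t-BuOH (3 equiv), THF, −78 → −30 °C; pH 7 buffer quench at low temperature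
Reagents that add atoms: none
Why: Electron transfer from SmI2 to the methyl ketone gives a samarium ketyl whose carbon (C2) adds to the β-carbon (C1) of the exocyclic enoate; a second electron turns the α-ester radical into the samarium enolate, which t-BuOH protonates. The closest known reaction type is the SmI2 ketyl–olefin reductive cyclisation of keto-enoates to 2-(alkoxycarbonylmethyl)cycloalkanols. The cyclohexane closes in the 6-exo-trig mode, and because the 3-oxobutyl chain on C5 can reach C1 only across its own face of the oxolane, the bridged bicycle forms with C1 fixed relative to C5. At C2 a chair-like transition state should place the bulky O–Sm(III) group pseudo-equatorial and anti to the developing enolate, with the methyl group axial towards C8–H, so the hydroxyl ends trans to the CH2CO2Et arm and on the side of the O6–C7 bridge. The step needs reduction of the ketone in preference to the enoate and closure onto a fully substituted alkene carbon; the polarity match of nucleophilic ketyl and electron-poor alkene, the absence of HMPA and the low temperature should secure this, and C8 is safe because no base is present.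

**Step 17**
Reactants: 27 the bicyclic hydroxy ester
Product: 28 ethyl 2-[(1S,2S,5R,8S)-2-methyl-5-[(2R)-1-(TBSO)propan-2-yl]-8-[3-(TBDPSO)propyl]-2-(TMSO)-6-oxabicyclo[3.2.1]octan-1-yl]acetate
Conditions: TMSOTf, 2,6-lutidine, CH2Cl2, −78 °C (on freshly prepared 27)
Reagents that add atoms: trimethylsilyl trifluoromethanesulfonate, C[Si](C)(C)OS(=O)(=O)C(F)(F)F
Why: Silylation of the hindered tertiary alcohol with the silyl triflate masks it against lactonisation onto the ester and against later five-membered ether formation with the primary iodide.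

**Step 18**
Reactants: 28 the TMS-protected ester
Product: 29 2-[(1S,2S,5R,8S)-2-methyl-5-[(2R)-1-(TBSO)propan-2-yl]-8-[3-(TBDPSO)propyl]-2-(TMSO)-6-oxabicyclo[3.2.1]octan-1-yl]ethan-1-ol
Conditions: DIBAL-H (2.5 equiv), CH2Cl2, −78 → −20 °C; Rochelle salt work-up
Reagents that add atoms: none
Why: DIBAL-H reduction of the ester to the primary alcohol under a neutral work-up should keep the tertiary TMS ether.

**Step 19**
Reactants: 29 the primary alcohol
Product: 30 (1S,2S,5R,8S)-1-(2-iodoethyl)-2-methyl-5-[(2R)-1-(TBSO)propan-2-yl]-8-[3-(TBDPSO)propyl]-2-(TMSO)-6-oxabicyclo[3.2.1]octane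
Conditions: I2, PPh3, imidazole, CH2Cl2, 0 °C
Reagents that add atoms: iodine, II
Why: Appel-type iodination of the unhindered primary alcohol under imidazole buffering; the iodide is used without storage.

**Step 20**
Reactants: 31 (3E)-4-[(1R,5S)-2,5,6,6-tetramethylcyclohex-2-en-1-yl]but-3-en-2-one (cis-α-irone)
Product: 34 (1E)-1-[(1R,5S)-2,5,6,6-tetramethylcyclohex-2-en-1-yl]but-1-en-3-yne, via lithium dienolate 32 (not isolated), via enol phosphate 33 (not isolated)
Conditions: LDA (commercial solution, 1.05 equiv), THF, −78 °C; ClP(O)(OEt)2, −78 °C → rt; LDA (2.3 equiv), −78 °C → rt; H2O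
Reagents that add atoms: none
Why: Methyl ketone to terminal alkyne by enol phosphate elimination: kinetic deprotonation at the methyl group, O-phosphorylation and base-induced elimination, with the low temperature meant to spare the bis-allylic ring C–H.

**Step 21**
Reactants: 34 the enyne
Product: 36 (1E,3E)-1-iodo-2-methyl-4-[(1R,5S)-2,5,6,6-tetramethylcyclohex-2-en-1-yl]buta-1,3-diene, via alkenylalane 35 (not isolated)
Conditions: Me3Al, Cp2ZrCl2 (0.25 equiv), CH2Cl2, 0 °C → rt; I2, THF, −30 → 0 °C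
Reagents that add atoms: trimethylaluminium, C[Al](C)C; iodine, II
Why: Zirconium-catalysed carboalumination adds methyl and aluminium syn across the terminal alkyne (methyl to the internal carbon), and iodinolysis of the alkenyl–aluminium bond with retention should give the (1E,3E)-iodide.

**Step 22**
Reactants: 30 the bicyclic primary iodide; 36 the dienyl iodide
Product: 38 (1S,2S,5R,8S)-2-methyl-1-[(3E,5E)-4-methyl-6-[(1R,5S)-2,5,6,6-tetramethylcyclohex-2-en-1-yl]hexa-3,5-dien-1-yl]-5-[(2R)-1-(TBSO)propan-2-yl]-8-[3-(TBDPSO)propyl]-2-(TMSO)-6-oxabicyclo[3.2.1]octane, via alkylzinc iodide 37 (not isolated)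
Conditions: 30, Zn dust, LiCl, THF, 40 °C; then 36, Pd(PPh3)4 (5 mol %), THF, rt
Reagents that add atoms: none
Why: Negishi cross-coupling: zinc insertion into the primary C–I bond and palladium-catalysed coupling of the alkylzinc iodide with the alkenyl iodide, which retains the alkene geometry and leaves the silyl ethers alone.

**Step 23**
Reactants: 38 the tris-silyl ether
Product: 39 (1S,2S,5R,8S)-5-[(2R)-1-hydroxypropan-2-yl]-2-methyl-1-[(3E,5E)-4-methyl-6-[(1R,5S)-2,5,6,6-tetramethylcyclohex-2-en-1-yl]hexa-3,5-dien-1-yl]-8-[3-(TBDPSO)propyl]-6-oxabicyclo[3.2.1]octan-2-ol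
Conditions: CSA (cat.), MeOH/CH2Cl2, 0 °C
Reagents that add atoms: none
Why: Acid-catalysed methanolysis should remove the primary TBS and the tertiary TMS ethers while the much more acid-stable primary TBDPS ether remains.

**Step 24**
Reactants: 39 the primary/tertiary diol
Product: 40 (2S)-2-[(1S,2S,5R,8S)-2-hydroxy-2-methyl-1-[(3E,5E)-4-methyl-6-[(1R,5S)-2,5,6,6-tetramethylcyclohex-2-en-1-yl]hexa-3,5-dien-1-yl]-8-[3-(TBDPSO)propyl]-6-oxabicyclo[3.2.1]octan-5-yl]propanal
Conditions: Dess–Martin periodinane, NaHCO3, CH2Cl2, 0 °C → rt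
Reagents that add atoms: none
Why: Buffered Dess–Martin oxidation converts only the primary alcohol into the aldehyde (the tertiary alcohol is inert) and should not epimerise the α-centre C9.

**Step 25**
Reactants: 40 the TBDPS-protected hydroxy aldehyde
Product: 41 (2S)-2-[(1S,2S,5R,8S)-2-hydroxy-8-(3-hydroxypropyl)-2-methyl-1-[(3E,5E)-4-methyl-6-[(1R,5S)-2,5,6,6-tetramethylcyclohex-2-en-1-yl]hexa-3,5-dien-1-yl]-6-oxabicyclo[3.2.1]octan-5-yl]propanal (CNP0419303.1)
Conditions: HF·pyridine, pyridine, THF, 0 °C → rt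
Reagents that add atoms: none
Why: Fluoride-mediated cleavage of the silyl ether with pyridine-buffered HF avoids the basic conditions that could epimerise the α-branched aldehyde.

**Compound list**
1 | δ-valerolactone (oxan-2-one) | O=C1CCCCO1 | starting material
2 | sodium 5-hydroxypentanoate | [Na+].[O-]C(=O)CCCCO | intermediate (not isolated)
3 | tert-butyldiphenylsilyl 5-(TBDPSO)pentanoate | CC(C)(C)[Si](c1ccccc1)(c1ccccc1)OCCCCC(=O)O[Si](c1ccccc1)(c1ccccc1)C(C)(C)C | intermediate (not isolated)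
4 | 5-(TBDPSO)pentanoic acid | OC(=O)CCCCO[Si](c1ccccc1)(c1ccccc1)C(C)(C)C | intermediate
5 | (4R)-4-benzyl-1,3-oxazolidin-2-one | O=C1N[C@H](Cc2ccccc2)CO1 | starting material
6 | 5-(TBDPSO)pentanoic pivalic anhydride | CC(C)(C)C(=O)OC(=O)CCCCO[Si](c1ccccc1)(c1ccccc1)C(C)(C)C | intermediate (not isolated)
7 | (4R)-4-benzyl-3-[5-(TBDPSO)pentanoyl]-1,3-oxazolidin-2-one | O=C1OC[C@@H](Cc2ccccc2)N1C(=O)CCCCO[Si](c1ccccc1)(c1ccccc1)C(C)(C)C | intermediate
8 | methyl (2R)-3-hydroxy-2-methylpropanoate | COC(=O)[C@H](C)CO | starting material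
9 | methyl (2R)-2-methyl-3-(TBSO)propanoate | COC(=O)[C@H](C)CO[Si](C)(C)C(C)(C)C | intermediate
10 | (2R)-2-methyl-3-(TBSO)propanal | O=C[C@H](C)CO[Si](C)(C)C(C)(C)C | intermediate
11 | (Z)-dibutylboron enolate of 7 | CCCCB(CCCC)O/C(=C\CCCO[Si](c1ccccc1)(c1ccccc1)C(C)(C)C)N1[C@H](Cc2ccccc2)COC1=O | intermediate (not isolated)
12 | (4R)-4-benzyl-3-[(2R,3S,4R)-3-hydroxy-4-methyl-5-(TBSO)-2-[3-(TBDPSO)propyl]pentanoyl]-1,3-oxazolidin-2-one | O=C1OC[C@@H](Cc2ccccc2)N1C(=O)[C@H](CCCO[Si](c1ccccc1)(c1ccccc1)C(C)(C)C)[C@@H](O)[C@H](C)CO[Si](C)(C)C(C)(C)C | intermediate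
13 | (2S,3S,4R)-4-methyl-5-(TBSO)-2-[3-(TBDPSO)propyl]pentane-1,3-diol | OC[C@H](CCCO[Si](c1ccccc1)(c1ccccc1)C(C)(C)C)[C@@H](O)[C@H](C)CO[Si](C)(C)C(C)(C)C | intermediate
14 | dibutylstannylene acetal of 13 (2,2-dibutyl-1,3,2-dioxastanninane) | CCCC[Sn]1(CCCC)OC[C@H](CCCO[Si](c2ccccc2)(c2ccccc2)C(C)(C)C)[C@H]([C@H](C)CO[Si](C)(C)C(C)(C)C)O1 | intermediate (not isolated)
15 | (2R,3S,4S)-4-[(benzyloxy)methyl]-2-methyl-1-(TBSO)-7-(TBDPSO)heptan-3-ol | c1ccccc1COC[C@H](CCCO[Si](c2ccccc2)(c2ccccc2)C(C)(C)C)[C@@H](O)[C@H](C)CO[Si](C)(C)C(C)(C)C | intermediate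
16 | (2R,4S)-4-[(benzyloxy)methyl]-2-methyl-1-(TBSO)-7-(TBDPSO)heptan-3-one | O=C([C@H](C)CO[Si](C)(C)C(C)(C)C)[C@H](COCc1ccccc1)CCCO[Si](c1ccccc1)(c1ccccc1)C(C)(C)C | intermediate
17 | 2-(2-bromoethyl)-2-methyl-1,3-dioxolane | CC1(CCBr)OCCO1 | starting material
18 | [2-(2-methyl-1,3-dioxolan-2-yl)ethyl]magnesium bromide | CC1(CC[Mg]Br)OCCO1 | intermediate (not isolated)
19 | (2R,3S,4S)-4-[(benzyloxy)methyl]-2-methyl-3-[2-(2-methyl-1,3-dioxolan-2-yl)ethyl]-1-(TBSO)-7-(TBDPSO)heptan-3-ol | O[C@]([C@H](C)CO[Si](C)(C)C(C)(C)C)(CCC1(C)OCCO1)[C@H](COCc1ccccc1)CCCO[Si](c1ccccc1)(c1ccccc1)C(C)(C)C | intermediate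
20 | (2R,3S,4S)-4-(hydroxymethyl)-2-methyl-3-[2-(2-methyl-1,3-dioxolan-2-yl)ethyl]-1-(TBSO)-7-(TBDPSO)heptan-3-ol | O[C@]([C@H](C)CO[Si](C)(C)C(C)(C)C)(CCC1(C)OCCO1)[C@H](CO)CCCO[Si](c1ccccc1)(c1ccccc1)C(C)(C)C | intermediate
21 | (2R,3S,4R)-3-hydroxy-4-methyl-3-[2-(2-methyl-1,3-dioxolan-2-yl)ethyl]-5-(TBSO)-2-[3-(TBDPSO)propyl]pentanoic acid | O[C@]([C@H](C)CO[Si](C)(C)C(C)(C)C)(CCC1(C)OCCO1)[C@H](C(=O)O)CCCO[Si](c1ccccc1)(c1ccccc1)C(C)(C)C | intermediate
22 | ethyl carbonic mixed anhydride of 21 | O[C@]([C@H](C)CO[Si](C)(C)C(C)(C)C)(CCC1(C)OCCO1)[C@H](C(=O)OC(=O)OCC)CCCO[Si](c1ccccc1)(c1ccccc1)C(C)(C)C | intermediate (not isolated)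
23 | (3R,4S,5R)-1-diazo-4-hydroxy-5-methyl-4-[2-(2-methyl-1,3-dioxolan-2-yl)ethyl]-6-(TBSO)-3-[3-(TBDPSO)propyl]hexan-2-one | O[C@]([C@H](C)CO[Si](C)(C)C(C)(C)C)(CCC1(C)OCCO1)[C@H](C(=O)C=[N+]=[N-])CCCO[Si](c1ccccc1)(c1ccccc1)C(C)(C)C | intermediate
24 | (4R,5S)-5-[2-(2-methyl-1,3-dioxolan-2-yl)ethyl]-5-[(2R)-1-(TBSO)propan-2-yl]-4-[3-(TBDPSO)propyl]oxolan-3-one | O=C1CO[C@]([C@H](C)CO[Si](C)(C)C(C)(C)C)(CCC2(C)OCCO2)[C@H]1CCCO[Si](c1ccccc1)(c1ccccc1)C(C)(C)C | intermediate
25 | ethyl (2Z)-2-[(4S,5R)-5-[2-(2-methyl-1,3-dioxolan-2-yl)ethyl]-5-[(2R)-1-(TBSO)propan-2-yl]-4-[3-(TBDPSO)propyl]oxolan-3-ylidene]acetate | CCOC(=O)/C=C1\CO[C@]([C@H](C)CO[Si](C)(C)C(C)(C)C)(CCC2(C)OCCO2)[C@H]1CCCO[Si](c1ccccc1)(c1ccccc1)C(C)(C)C | intermediate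
26 | ethyl (2Z)-2-[(4S,5R)-5-(3-oxobutyl)-5-[(2R)-1-(TBSO)propan-2-yl]-4-[3-(TBDPSO)propyl]oxolan-3-ylidene]acetate | CCOC(=O)/C=C1\CO[C@]([C@H](C)CO[Si](C)(C)C(C)(C)C)(CCC(C)=O)[C@H]1CCCO[Si](c1ccccc1)(c1ccccc1)C(C)(C)C | intermediate (precursor of the key step)
27 | ethyl 2-[(1S,2S,5R,8S)-2-hydroxy-2-methyl-5-[(2R)-1-(TBSO)propan-2-yl]-8-[3-(TBDPSO)propyl]-6-oxabicyclo[3.2.1]octan-1-yl]acetate | CCOC(=O)C[C@]12CO[C@]([C@H](C)CO[Si](C)(C)C(C)(C)C)(CC[C@]1(C)O)[C@H]2CCCO[Si](c1ccccc1)(c1ccccc1)C(C)(C)C | intermediate (product of the key step)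
28 | ethyl 2-[(1S,2S,5R,8S)-2-methyl-5-[(2R)-1-(TBSO)propan-2-yl]-8-[3-(TBDPSO)propyl]-2-(TMSO)-6-oxabicyclo[3.2.1]octan-1-yl]acetate | CCOC(=O)C[C@]12CO[C@]([C@H](C)CO[Si](C)(C)C(C)(C)C)(CC[C@]1(C)O[Si](C)(C)C)[C@H]2CCCO[Si](c1ccccc1)(c1ccccc1)C(C)(C)C | intermediate
29 | 2-[(1S,2S,5R,8S)-2-methyl-5-[(2R)-1-(TBSO)propan-2-yl]-8-[3-(TBDPSO)propyl]-2-(TMSO)-6-oxabicyclo[3.2.1]octan-1-yl]ethan-1-ol | OCC[C@]12CO[C@]([C@H](C)CO[Si](C)(C)C(C)(C)C)(CC[C@]1(C)O[Si](C)(C)C)[C@H]2CCCO[Si](c1ccccc1)(c1ccccc1)C(C)(C)C | intermediate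
30 | (1S,2S,5R,8S)-1-(2-iodoethyl)-2-methyl-5-[(2R)-1-(TBSO)propan-2-yl]-8-[3-(TBDPSO)propyl]-2-(TMSO)-6-oxabicyclo[3.2.1]octane | ICC[C@]12CO[C@]([C@H](C)CO[Si](C)(C)C(C)(C)C)(CC[C@]1(C)O[Si](C)(C)C)[C@H]2CCCO[Si](c1ccccc1)(c1ccccc1)C(C)(C)C | intermediate
31 | (3E)-4-[(1R,5S)-2,5,6,6-tetramethylcyclohex-2-en-1-yl]but-3-en-2-one (cis-α-irone) | CC1=CC[C@H](C)C(C)(C)[C@@H]1/C=C/C(C)=O | starting material
32 | lithium (3E)-4-[(1R,5S)-2,5,6,6-tetramethylcyclohex-2-en-1-yl]buta-1,3-dien-2-olate | CC1=CC[C@H](C)C(C)(C)[C@@H]1/C=C/C(=C)O[Li] | intermediate (not isolated)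
33 | diethyl (3E)-4-[(1R,5S)-2,5,6,6-tetramethylcyclohex-2-en-1-yl]buta-1,3-dien-2-yl phosphate | CC1=CC[C@H](C)C(C)(C)[C@@H]1/C=C/C(=C)OP(=O)(OCC)OCC | intermediate (not isolated)
34 | (1E)-1-[(1R,5S)-2,5,6,6-tetramethylcyclohex-2-en-1-yl]but-1-en-3-yne | CC1=CC[C@H](C)C(C)(C)[C@@H]1/C=C/C#C | intermediate
35 | dimethyl[(1E,3E)-2-methyl-4-[(1R,5S)-2,5,6,6-tetramethylcyclohex-2-en-1-yl]buta-1,3-dien-1-yl]alumane | CC1=CC[C@H](C)C(C)(C)[C@@H]1/C=C/C(C)=C/[Al](C)C | intermediate (not isolated)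
36 | (1E,3E)-1-iodo-2-methyl-4-[(1R,5S)-2,5,6,6-tetramethylcyclohex-2-en-1-yl]buta-1,3-diene | CC1=CC[C@H](C)C(C)(C)[C@@H]1/C=C/C(C)=C/I | intermediate
37 | alkylzinc iodide from 30 (iodo[2-(bicyclooctan-1-yl)ethyl]zinc) | I[Zn]CC[C@]12CO[C@]([C@H](C)CO[Si](C)(C)C(C)(C)C)(CC[C@]1(C)O[Si](C)(C)C)[C@H]2CCCO[Si](c1ccccc1)(c1ccccc1)C(C)(C)C | intermediate (not isolated)
38 | (1S,2S,5R,8S)-2-methyl-1-[(3E,5E)-4-methyl-6-[(1R,5S)-2,5,6,6-tetramethylcyclohex-2-en-1-yl]hexa-3,5-dien-1-yl]-5-[(2R)-1-(TBSO)propan-2-yl]-8-[3-(TBDPSO)propyl]-2-(TMSO)-6-oxabicyclo[3.2.1]octane | CC1=CC[C@H](C)C(C)(C)[C@@H]1/C=C/C(C)=C/CC[C@]12CO[C@]([C@H](C)CO[Si](C)(C)C(C)(C)C)(CC[C@]1(C)O[Si](C)(C)C)[C@H]2CCCO[Si](c1ccccc1)(c1ccccc1)C(C)(C)C | intermediate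
39 | (1S,2S,5R,8S)-5-[(2R)-1-hydroxypropan-2-yl]-2-methyl-1-[(3E,5E)-4-methyl-6-[(1R,5S)-2,5,6,6-tetramethylcyclohex-2-en-1-yl]hexa-3,5-dien-1-yl]-8-[3-(TBDPSO)propyl]-6-oxabicyclo[3.2.1]octan-2-ol | CC1=CC[C@H](C)C(C)(C)[C@@H]1/C=C/C(C)=C/CC[C@]12CO[C@]([C@H](C)CO)(CC[C@]1(C)O)[C@H]2CCCO[Si](c1ccccc1)(c1ccccc1)C(C)(C)C | intermediate
40 | (2S)-2-[(1S,2S,5R,8S)-2-hydroxy-2-methyl-1-[(3E,5E)-4-methyl-6-[(1R,5S)-2,5,6,6-tetramethylcyclohex-2-en-1-yl]hexa-3,5-dien-1-yl]-8-[3-(TBDPSO)propyl]-6-oxabicyclo[3.2.1]octan-5-yl]propanal | CC1=CC[C@H](C)C(C)(C)[C@@H]1/C=C/C(C)=C/CC[C@]12CO[C@]([C@H](C)C=O)(CC[C@]1(C)O)[C@H]2CCCO[Si](c1ccccc1)(c1ccccc1)C(C)(C)C | intermediate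
41 | (2S)-2-[(1S,2S,5R,8S)-2-hydroxy-8-(3-hydroxypropyl)-2-methyl-1-[(3E,5E)-4-methyl-6-[(1R,5S)-2,5,6,6-tetramethylcyclohex-2-en-1-yl]hexa-3,5-dien-1-yl]-6-oxabicyclo[3.2.1]octan-5-yl]propanal (CNP0419303.1) | CC1=CC[C@H](C)C(C)(C)[C@@H]1/C=C/C(C)=C/CC[C@]12CO[C@]([C@H](C)C=O)(CC[C@]1(C)O)[C@H]2CCCO | target

**Step count and risks**
Total: 25 steps. Longest linear sequence: 21 steps (from 8 through steps 3–19 and 22–25; equally from 1 through steps 1, 2, 5–19 and 22–25).

Steps most likely to fail: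

1. Step 16 (key cyclisation). Simple reduction of the ketone to the open-chain secondary alcohol, or saturation of the enoate, may outrun ring closure onto the fully substituted C1; samarium bridging of the ketyl and ester oxygens could also erode the facial preference at C2. Fallback: the same C1–C2 bond can be closed as a tin-hydride radical chain instead of by electron transfer. Setting out from 26, Bu3SnH and AIBN in benzene at 80 °C would add a stannyl radical to the ketone oxygen; the O-stannyl ketyl would cyclise 6-exo onto the enoate and the resulting α-ester radical would be reduced by Bu3SnH to the O-tributylstannyl ether F1. Stirring with aqueous KF would cleave the Sn–O bond and return the route to 27.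

2. Step 9 (Grignard addition). Proton abstraction from the doubly α-branched ketone by the basic alkyl Grignard reagent (epimerisation at C8 or C9, β-elimination of benzyloxide, or β-hydride reduction) and incomplete chelation may lower both conversion and facial selectivity. Fallback: a smaller, far less basic alkynyl nucleophile replaces the alkyl reagent. Setting out from 16, the bromomagnesium acetylide F2 (from known 2-ethynyl-2-methyl-1,3-dioxolane and EtMgBr) would add under the same chelate control in CH2Cl2/Et2O to give the propargylic tertiary alcohol F3. Hydrogenation over Pd/C in EtOAc would then saturate the triple bond and cleave the benzyl ether in one operation, returning to 20 and replacing steps 9 and 10.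

3. Step 14 (Wittig olefination). Addition of the stabilised ylide to the hindered ketone may be slow, and prolonged heating could epimerise C8 towards the unwanted isomer. Fallback: a two-stage olefination through an alkynyl carbinol. Setting out from 24, lithium ethoxyacetylide F4 (ethoxyacetylene, n-BuLi, THF, −78 °C) would add to the ketone at low temperature to give the 3-(ethoxyethynyl)oxolan-3-ol F5 as a mixture at the new carbinol carbon. A Meyer–Schuster rearrangement (AuCl3 cat., EtOH, CH2Cl2, rt) would convert it into the ethyl enoate 25, possibly as a Z/E mixture, both isomers of which lead to 27.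

**Further compounds**
F1 | step 16 | O-tributylstannyl ether of 27 | CCOC(=O)C[C@]12CO[C@]([C@H](C)CO[Si](C)(C)C(C)(C)C)(CC[C@]1(C)O[Sn](CCCC)(CCCC)CCCC)[C@H]2CCCO[Si](c1ccccc1)(c1ccccc1)C(C)(C)C
F2 | step 9 | bromo[(2-methyl-1,3-dioxolan-2-yl)ethynyl]magnesium | CC1(C#C[Mg]Br)OCCO1
F3 | step 9 | (2R,3S,4S)-4-[(benzyloxy)methyl]-2-methyl-3-[(2-methyl-1,3-dioxolan-2-yl)ethynyl]-1-(TBSO)-7-(TBDPSO)heptan-3-ol | O[C@]([C@H](C)CO[Si](C)(C)C(C)(C)C)(C#CC1(C)OCCO1)[C@H](COCc1ccccc1)CCCO[Si](c1ccccc1)(c1ccccc1)C(C)(C)C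
F4 | step 14 | lithium ethoxyacetylide | [Li]C#COCC
F5 | step 14 | 3-(ethoxyethynyl)oxolan-3-ol derived from 24 (both epimers at the carbinol carbon) | CCOC#CC1(O)CO[C@]([C@H](C)CO[Si](C)(C)C(C)(C)C)(CCC2(C)OCCO2)[C@H]1CCCO[Si](c1ccccc1)(c1ccccc1)C(C)(C)C
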